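The easy step comes first: I set down the scheme, the flask and what is asked.

    free monomer + initiator → living end + monomer in chains (k1 = 75 /M/h)
    free monomer + living end → monomer in chains + living end, rate k2*[living end]*[free monomer] (k2 = 740 /M/h)
    initiator → spent initiator A (k3 = 0.11 /h)
    initiator + impurity → spent initiator B (k4 = 1.2 × 10⁵ /M/h)
    pre-initiator → initiator (k5 = 0.92 /h)

free monomer 20 mM; pre-initiator 0.48 mM; impurity 0.71 mM; time 25 h

- the average divides the monomer in chains by the number of chains begun, living and dead together
- run time (flask): 25 h

* average number of monomer units in a chain (chains begun, living or dead) at 25 h
* part of the free monomer that has reacted at 25 h

I turn the question round and ask what the flask would need for the half-life of its free monomer to equal the run of 25 h. That takes 0.0375 mM of living ends, or 7.81% of the pre-initiator charge.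

Each initiator chooses between impurity and free monomer, and at the start the impurity wins by a capture ratio (a selectivity factor) of 56.8, which is 1.75 powers of ten. The impurity charge exceeds the pre-initiator charge, so I let the whole pre-initiator charge meet impurity, leaving a fraction 32.4% of the impurity. Holding free monomer at its charge, I integrate the ratio. The share of pre-initiator that starts chains is the natural logarithm of one over that fraction, divided by the capture ratio and by the pre-initiator charge as a fraction of the impurity charge: 2.94%.

That share stands 0.425 powers of ten short of the need. It gives a chain half-life, the natural logarithm of two over the growth constant times the living ends, of 66.5 h. So I commit to 22.9% reacted and chains of 326.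

The forecast gives 308 (285 to 335) and 20.8% (19% to 23%), both below mine. Like my reckoning, it starts from an impurity that “scavenges initiator far faster than monomer can capture it”.

The flask gives 313 and 20.7%. Its free monomer half-life reads 71 h at 25.0 h, longer than my 66.5 h and longer than the run of 25 h. So 79% of the charged free monomer stands unreacted in this flask. For the same flask read at 2.5 d, my half-life gives 46.5% reacted, and that flask shows 43.7%.

The constants were set for the occasion; the run is a simulation.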